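**Strategy.** Atoms follow 1-benzoxepine numbering (O1, C2–C5, C5a, C6–C9, C9a). The plan closes both rings in one flask across the ring-fusion bond C5a–C9a and the ring alkene C3=C4. It exploits that C9a is a ketal-level carbon next to O1, and that a temporary C5 ketone turns C5a into an enol silane carbon and C4 into a vinyl ketone terminus. TMSOTf opens a dioxolane (C9a, O1, C2 and its CH2O arm) so that C5a attacks C9a with inversion, closing the cyclohexane; ruthenium metathesis then closes the oxepenone. The precursor is an acyclic bromo ketal carrying a 2-silyloxydiene and an isopropenyl group. The ketone is removed afterwards.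

Key step: step 11

Assumption: (2S,5S)-2,5-diphenylpyrrolidine is taken as the catalyst enantiomer that gives the (R)-α-bromo aldehyde 5; should the sense of induction be the opposite, its enantiomer is used.

Step 1
Reactants: 1 3,3-dimethylglutaric anhydride
Product: 2 4,4-dimethyloxan-2-one
Conditions: NaBH4, THF, 0 °C to rt; aq. HCl
Reagents that add atoms: none
Why: Hydride reduction of one carbonyl of the symmetrical cyclic anhydride and acid lactonisation should give the δ-lactone (anhydride-to-lactone reduction), with no regiochemical issue.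

Step 2
Reactants: 2 4,4-dimethyloxan-2-one
Product: 3 5-hydroxy-N-methoxy-N,3,3-trimethylpentanamide
Conditions: MeNHOMe·HCl, AlMe3, CH2Cl2, 0 °C to rt
Reagents that add atoms: N,O-dimethylhydroxylamine hydrochloride, CNOC.Cl
Why: Weinreb aminolysis of the lactone by the aluminium amide should open the ring to the hydroxy Weinreb amide.

Step 3
Reactants: 3 5-hydroxy-N-methoxy-N,3,3-trimethylpentanamide
Product: 4 N-methoxy-N,3,3-trimethyl-5-oxopentanamide
Conditions: TEMPO (10 mol %), PhI(OAc)2, CH2Cl2, rt
Reagents that add atoms: none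
Why: TEMPO-catalysed oxidation should take the primary alcohol to the aldehyde without touching the amide.

Step 4
Reactants: 4 N-methoxy-N,3,3-trimethyl-5-oxopentanamide
Product: 6 (R)-4-bromo-5-hydroxy-N-methoxy-N,3,3-trimethylpentanamide, via bromo aldehyde 5 (not isolated)
Conditions: (2S,5S)-2,5-diphenylpyrrolidine (20 mol %), PhCO2H, 4,4-dibromo-2,6-di-tert-butylcyclohexa-2,5-dien-1-one, CH2Cl2/pentane, −40 °C; then NaBH4, MeOH, 0 °C
Reagents that add atoms: 4,4-dibromo-2,6-di-tert-butylcyclohexa-2,5-dien-1-one, CC(C)(C)C1=CC(Br)(Br)C=C(C(C)(C)C)C1=O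
Why: Enamine-catalysed enantioselective α-bromination of the aldehyde (catalyst control sets the bromine-bearing centre, later C7) followed by borohydride reduction in the same flask should secure the labile α-bromo aldehyde as the configurationally stable bromohydrin.

Step 5
Reactants: 6 (R)-4-bromo-5-hydroxy-N-methoxy-N,3,3-trimethylpentanamide
Product: 9 (S)-4-bromo-N-methoxy-N,3,3-trimethyl-7-oxooctanamide, via triflate 7 (not isolated), via hydrazone 8 (not isolated)
Conditions: Tf2O, 2,6-lutidine, CH2Cl2, −78 °C; acetone N,N-dimethylhydrazone, LiN(i-Pr)2, THF, −78 °C; aq. oxalic acid, rt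
Reagents that add atoms: acetone N,N-dimethylhydrazone, CC(C)=NN(C)C; water, O
Why: SN2 alkylation of the lithium aza-enolate of acetone dimethylhydrazone by the primary triflate (the neopentyl secondary bromide is inert) and hydrolysis should give the methyl ketone without touching the bromine-bearing centre.

Step 6
Reactants: 10 3-methylbut-2-en-1-ol (prenol)
Product: 11 (S)-(3,3-dimethyloxiran-2-yl)methanol
Conditions: Ti(OiPr)4 (10 mol %), L-(+)-diethyl tartrate (12 mol %), t-BuOOH, 4 Å molecular sieves, CH2Cl2, −20 °C
Reagents that add atoms: tert-butyl hydroperoxide, CC(C)(C)OO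
Why: Sharpless asymmetric epoxidation, in which the L-tartrate ligand should set the (S) centre (later C2).

Step 7
Reactants: 11 (S)-(3,3-dimethyloxiran-2-yl)methanol
Product: 12 (R)-3-methylbut-3-ene-1,2-diol
Conditions: Ti(OiPr)4 (1.5 equiv), CH2Cl2, rt; aq. tartaric acid
Reagents that add atoms: none
Why: Titanium alkoxide-mediated epoxide-to-allylic alcohol isomerisation, in which the tertiary C–O bond should break with loss of a methyl proton while the secondary C–O bond and its configuration are kept.

Step 8
Reactants: 9 (S)-4-bromo-N-methoxy-N,3,3-trimethyl-7-oxooctanamide; 12 (R)-3-methylbut-3-ene-1,2-diol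
Product: 13 (S)-4-bromo-N-methoxy-N,3,3-trimethyl-6-[(2R,4R)-2-methyl-4-(prop-1-en-2-yl)-1,3-dioxolan-2-yl]hexanamide
Conditions: PPTS (10 mol %), benzene, reflux, Dean–Stark trap; chromatographic separation of the two ketal epimers, the unwanted one re-equilibrated under the same conditions
Reagents that add atoms: none
Why: Acid-catalysed ketalisation of the methyl ketone with the 1,2-diol should give both epimers at the ketal carbon, and the one with methyl cis to isopropenyl is taken on because this temporary ring relays its configuration to C9a in step 11.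

Step 9
Reactants: 13 (2R,4R)-dioxolane Weinreb amide
Product: 14 (S)-6-bromo-5,5-dimethyl-8-[(2R,4R)-2-methyl-4-(prop-1-en-2-yl)-1,3-dioxolan-2-yl]oct-1-en-3-one
Conditions: CH2=CHMgBr, THF, −20 °C; cold aq. NH4Cl
Reagents that add atoms: vinylmagnesium bromide, C=C[Mg]Br
Why: Weinreb ketone synthesis, in which the chelated tetrahedral intermediate should stop at single addition and collapse to the vinyl ketone on work-up.

Step 10
Reactants: 14 vinyl ketone
Product: 15 trimethyl{[(6S)-6-bromo-5,5-dimethyl-8-[(2R,4R)-2-methyl-4-(prop-1-en-2-yl)-1,3-dioxolan-2-yl]octa-1,3-dien-3-yl]oxy}silane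
Conditions: LiN(i-Pr)2, Me3SiCl (internal quench), THF, −78 °C; Et3N, pentane, filtration
Reagents that add atoms: chlorotrimethylsilane, C[Si](C)(C)Cl
Why: Kinetic deprotonation at the only enolisable position (the CH2 between the ketone and the quaternary carbon) and O-silylation should give the 2-silyloxy-1,3-diene (silyl enol ether formation).

Step 11
Reactants: 15 2-silyloxydiene ketal
Product: 18 (2R,5aS,7S,9aS)-7-bromo-2-(hydroxymethyl)-3,6,6,9a-tetramethyl-5a,6,7,8,9,9a-hexahydro-1-benzoxepin-5(2H)-one, via monocyclic vinyl ketone 16 (not isolated), via bicyclic silyl ether 17 (not isolated)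
Conditions: TMSOTf (10 mol %), 2,6-di-tert-butyl-4-methylpyridine (20 mol %), CH2Cl2, −78 °C; then second-generation Hoveyda–Grubbs catalyst (5 mol %) added to the same flask, 40 °C; aq. HCl/THF work-up
Reagents that add atoms: none
Why: TMSOTf should silylate the less hindered primary oxygen of the dioxolane, and the enol silane carbon C5a should displace it from C9a within the contact ion pair (intramolecular Mukaiyama-type ketal alkylation), the silyl group of the enol ether ending on the freed primary oxygen and the C5 ketone reappearing as a vinyl ketone. This closes the cyclohexane in a 6-(enolexo)-exo mode through a chair with bromine and the dienyl chain equatorial; C9a is set by inversion of the (2R) ketal carbon, so that methyl becomes axial and O1 equatorial, and C5a is set by the chair (hydrogen axial, trans to the C9a methyl). The ruthenium alkylidene should then join the vinyl ketone carbon C4 to the isopropenyl carbon C3 by ring-closing metathesis with loss of ethylene, a 7-membered ring closure in which the ring enforces the Z alkene. The closest known reaction types are ketal-initiated enol silane cyclisations and enone–olefin ring-closing metathesis, run here in one flask. The step needs cleavage of the primary and not the secondary ketal C–O bond (secured by the steric bias of silylation) and attack before the ion pair relaxes to a free oxocarbenium ion (secured by −78 °C and the strongly nucleophilic enol silane).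

Step 12
Reactants: 18 bicyclic hydroxy enone
Product: 19 (2R,5aS,7S,9aS)-7-bromo-2-(bromomethyl)-3,6,6,9a-tetramethyl-5a,6,7,8,9,9a-hexahydro-1-benzoxepin-5(2H)-one
Conditions: CBr4, PPh3, CH2Cl2, 0 °C
Reagents that add atoms: tetrabromomethane, BrC(Br)(Br)Br
Why: Appel reaction, in which SN2 displacement of the oxyphosphonium ion by bromide at the primary carbon should leave the enone and all stereocentres untouched.

Step 13
Reactants: 19 bicyclic bromo enone
Product: 20 (2R,5aR,7S,9aS)-7-bromo-2-(bromomethyl)-3,6,6,9a-tetramethyl-2,5,5a,6,7,8,9,9a-octahydro-1-benzoxepin-5-ol (both C5 epimers)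
Conditions: NaBH4, CeCl3·7H2O, MeOH, −40 °C
Reagents that add atoms: none
Why: Luche reduction should add hydride 1,2 to the enone and spare the alkyl bromides at low temperature; the new C5 centre is of no consequence because it is removed in the next step.

Step 14
Reactants: 20 allylic alcohol
Product: 21 palisadin B
Conditions: Et3SiH, CF3CO2H, CH2Cl2, −40 °C
Reagents that add atoms: none
Why: Ionic hydrogenation, in which acid ionises the allylic alcohol and Et3SiH should deliver hydride to the secondary terminus C5 of the allyl cation (the tertiary terminus C3 is hindered and deactivated by the adjacent C2–O bond), removing the temporary oxygen and keeping the C3=C4 alkene.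

**Compound list**

1 | 3,3-dimethylglutaric anhydride (4,4-dimethyloxane-2,6-dione) | CC1(C)CC(=O)OC(=O)C1 | starting material
2 | 4,4-dimethyloxan-2-one | CC1(C)CCOC(=O)C1 | intermediate
3 | 5-hydroxy-N-methoxy-N,3,3-trimethylpentanamide | CON(C)C(=O)CC(C)(C)CCO | intermediate
4 | N-methoxy-N,3,3-trimethyl-5-oxopentanamide | CON(C)C(=O)CC(C)(C)CC=O | intermediate
5 | (R)-4-bromo-N-methoxy-N,3,3-trimethyl-5-oxopentanamide | CON(C)C(=O)CC(C)(C)[C@@H](Br)C=O | intermediate
6 | (R)-4-bromo-5-hydroxy-N-methoxy-N,3,3-trimethylpentanamide | CON(C)C(=O)CC(C)(C)[C@@H](Br)CO | intermediate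
7 | (R)-2-bromo-5-[methoxy(methyl)amino]-3,3-dimethyl-5-oxopentyl trifluoromethanesulfonate | CON(C)C(=O)CC(C)(C)[C@@H](Br)COS(=O)(=O)C(F)(F)F | intermediate
8 | (S)-4-bromo-7-(2,2-dimethylhydrazinylidene)-N-methoxy-N,3,3-trimethyloctanamide | CON(C)C(=O)CC(C)(C)[C@@H](Br)CCC(C)=NN(C)C | intermediate
9 | (S)-4-bromo-N-methoxy-N,3,3-trimethyl-7-oxooctanamide | CON(C)C(=O)CC(C)(C)[C@@H](Br)CCC(C)=O | intermediate
10 | 3-methylbut-2-en-1-ol (prenol) | CC(C)=CCO | starting material
11 | (S)-(3,3-dimethyloxiran-2-yl)methanol | OC[C@@H]1OC1(C)C | intermediate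
12 | (R)-3-methylbut-3-ene-1,2-diol | OC[C@H](O)C(C)=C | intermediate
13 | (S)-4-bromo-N-methoxy-N,3,3-trimethyl-6-[(2R,4R)-2-methyl-4-(prop-1-en-2-yl)-1,3-dioxolan-2-yl]hexanamide (methyl cis to isopropenyl) | CON(C)C(=O)CC(C)(C)[C@@H](Br)CC[C@]1(C)OC[C@@H](C(C)=C)O1 | intermediate
14 | (S)-6-bromo-5,5-dimethyl-8-[(2R,4R)-2-methyl-4-(prop-1-en-2-yl)-1,3-dioxolan-2-yl]oct-1-en-3-one | C=CC(=O)CC(C)(C)[C@@H](Br)CC[C@]1(C)OC[C@@H](C(C)=C)O1 | intermediate
15 | trimethyl{[(6S)-6-bromo-5,5-dimethyl-8-[(2R,4R)-2-methyl-4-(prop-1-en-2-yl)-1,3-dioxolan-2-yl]octa-1,3-dien-3-yl]oxy}silane | C=CC(O[Si](C)(C)C)=CC(C)(C)[C@@H](Br)CC[C@]1(C)OC[C@@H](C(C)=C)O1 | intermediate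
16 | 1-[(1S,3S,6S)-3-bromo-2,2,6-trimethyl-6-{[(2R)-3-methyl-1-(trimethylsilyloxy)but-3-en-2-yl]oxy}cyclohexyl]prop-2-en-1-one | C=CC(=O)[C@H]1C(C)(C)[C@@H](Br)CC[C@]1(C)O[C@@H](CO[Si](C)(C)C)C(C)=C | intermediate
17 | (2R,5aS,7S,9aS)-7-bromo-3,6,6,9a-tetramethyl-2-[(trimethylsilyloxy)methyl]-5a,6,7,8,9,9a-hexahydro-1-benzoxepin-5(2H)-one | CC1=CC(=O)[C@H]2C(C)(C)[C@@H](Br)CC[C@]2(C)O[C@H]1CO[Si](C)(C)C | intermediate
18 | (2R,5aS,7S,9aS)-7-bromo-2-(hydroxymethyl)-3,6,6,9a-tetramethyl-5a,6,7,8,9,9a-hexahydro-1-benzoxepin-5(2H)-one | CC1=CC(=O)[C@H]2C(C)(C)[C@@H](Br)CC[C@]2(C)O[C@H]1CO | intermediate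
19 | (2R,5aS,7S,9aS)-7-bromo-2-(bromomethyl)-3,6,6,9a-tetramethyl-5a,6,7,8,9,9a-hexahydro-1-benzoxepin-5(2H)-one | CC1=CC(=O)[C@H]2C(C)(C)[C@@H](Br)CC[C@]2(C)O[C@H]1CBr | intermediate
20 | (2R,5aR,7S,9aS)-7-bromo-2-(bromomethyl)-3,6,6,9a-tetramethyl-2,5,5a,6,7,8,9,9a-octahydro-1-benzoxepin-5-ol (both C5 epimers) | CC1=CC(O)[C@H]2C(C)(C)[C@@H](Br)CC[C@]2(C)O[C@H]1CBr | intermediate
21 | palisadin B, (2R,5aS,7S,9aS)-7-bromo-2-(bromomethyl)-3,6,6,9a-tetramethyl-2,5,5a,6,7,8,9,9a-octahydro-1-benzoxepine | CC1=CC[C@H]2C(C)(C)[C@@H](Br)CC[C@]2(C)O[C@H]1CBr | target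

**Count.** Total steps: 14. Longest linear sequence: 12 steps (steps 1–5 and 8–14); steps 6–7 make the diol 12 that enters at step 8.

**Steps most likely to fail, with fallbacks**

1. Step 11. What may go wrong: the silylated ketal may ionise to a free oxocarbenium ion before the carbon–carbon bond forms, so that the relay of configuration from the dioxolane to C9a is lost (poor facial selectivity). The new tertiary ether may be lost again by β-elimination through the C5 ketone. The metathesis between an electron-poor vinyl ketone and a hindered 1,1-disubstituted alkene may stall. Fallback (sets out from 13, comes back at 18): the ring alkene is made by aldol condensation and not by metathesis. MeMgBr should convert the Weinreb amide 13 into methyl ketone F1. TMSCl/NaI/Et3N should give the more substituted silyl enol ether F2. TiCl4 at −78 °C should close the cyclohexane by the same ketal alkylation and, after aqueous work-up, give acetylcyclohexane F3. Ozonolysis (O3, then Me2S) should cleave the isopropenyl group to the methyl ketone of diketone F4. KOt-Bu in t-BuOH should then effect the intramolecular aldol condensation of the ring acetyl group onto the less hindered α-alkoxy ketone and close the oxepenone 18.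

2. Step 14. What may go wrong: hydride capture at the tertiary terminus of the allyl cation (alkene transposition), or cleavage of the C5a–C9a bond from the cation with assistance of O1 (ring fragmentation). Fallback (sets out from 20, comes back at 21): no free cation is formed. ClCO2Me/pyridine should give allylic carbonate F5, and Pd(PPh3)4 with NaBH4 in THF should reduce it through the π-allyl palladium complex, hydride attacking the less hindered terminus C5.

3. Step 5. What may go wrong: E2 loss of triflate or bromide participation during the displacement next to the bromine-bearing carbon (erosion of C7), or acylation of the aza-enolate by the Weinreb amide. Fallback (sets out from 6 through the same triflate 7, comes back at 9): a softer carbon nucleophile and a later oxidation. Allylmagnesium bromide with catalytic CuI should displace the triflate to give terminal alkene F6, and Wacker oxidation (PdCl2, CuCl, O2, DMF/H2O) should give methyl ketone 9.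

**Further compounds**

F1 | step 11 | (S)-5-bromo-4,4-dimethyl-7-[(2R,4R)-2-methyl-4-(prop-1-en-2-yl)-1,3-dioxolan-2-yl]heptan-2-one | CC(=O)CC(C)(C)[C@@H](Br)CC[C@]1(C)OC[C@@H](C(C)=C)O1
F2 | step 11 | trimethylsilyl enol ether of F1 (enol double bond towards the quaternary carbon) | C[Si](C)(C)OC(C)=CC(C)(C)[C@@H](Br)CC[C@]1(C)OC[C@@H](C(C)=C)O1
F3 | step 11 | 1-[(1S,3S,6S)-3-bromo-6-{[(2R)-1-hydroxy-3-methylbut-3-en-2-yl]oxy}-2,2,6-trimethylcyclohexyl]ethan-1-one | CC(=O)[C@H]1C(C)(C)[C@@H](Br)CC[C@]1(C)O[C@@H](CO)C(C)=C
F4 | step 11 | (3S)-3-{[(1S,2S,4S)-2-acetyl-4-bromo-1,3,3-trimethylcyclohexyl]oxy}-4-hydroxybutan-2-one | CC(=O)[C@H]1C(C)(C)[C@@H](Br)CC[C@]1(C)O[C@@H](CO)C(C)=O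
F5 | step 14 | methyl carbonate of allylic alcohol 20 (at C5) | CC1=CC(OC(=O)OC)[C@H]2C(C)(C)[C@@H](Br)CC[C@]2(C)O[C@H]1CBr
F6 | step 5 | (S)-4-bromo-N-methoxy-N,3,3-trimethyloct-7-enamide | CON(C)C(=O)CC(C)(C)[C@@H](Br)CCC=C
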